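**Plan**

- Retrosynthetic cuts: O1–C2 and C2–C3 (ring C, with ring B arriving as an aroyl unit); C4–C4a (a two-carbon C3–C4 unit added to ring A); C8–C8a and C6–C7 of ring A (benzannulation); and the benzylic C–aryl bond of the side chain.
- Enabling feature: ring A (C4a, C5, C6, C7, C8, C8a) is a phloroglucinol whose three oxygens have different fates (O1 in ring C, O7 free, O5 peri to C4=O). Its C8 carries the stereogenic 1-arylethyl group between the O1- and O7-bearing carbons. This is the OH / R / OSi pattern that a vinylketene and a siloxyalkyne deliver.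
- Forward order: side-chain stereocentre, siloxyalkyne, ring A by benzannulation with 3-ethoxycyclobutenone (its ethoxy becomes O5), the C3–C4 unit at C4a by ortho-hydroxyalkylation and oxidation, ring B by enolate aroylation, ring C by cyclodehydration, deprotection last.
- Stereochemistry: the single (R) centre is set by an enantioconvergent nickel/pybox Negishi arylation of a racemic propargylic bromide and is only carried afterwards. Ring A sees no acid until it bears the deactivating carbonyl.

Key step: step 7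

Assumption: the pybox antipode for step 4 is chosen by analogy with known aryl/methyl/silylalkynyl couplings so that the (R)-alkyne results; enantiomeric purity would be checked at 10 and, if needed, raised by recrystallising a later crystalline intermediate.

**Route**

Step 1
Reactants: 1 4-bromo-2,6-dimethoxyphenol
Product: 2 2-(benzyloxy)-5-bromo-1,3-dimethoxybenzene
Conditions: BnBr, K2CO3, DMF, 50 °C
Reagents that add atoms: benzyl bromide, BrCc1ccccc1
Why: Williamson ether synthesis, in which the phenoxide formed by K2CO3 is benzylated by SN2 attack on benzyl bromide despite the two flanking methoxy groups.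

Step 2
Reactants: 2 2-(benzyloxy)-5-bromo-1,3-dimethoxybenzene
Product: 5 (4-benzyloxy-3,5-dimethoxyphenyl)boronic acid, via aryllithium 3 (not isolated), via lithium triisopropoxyborate 4 (not isolated)
Conditions: n-BuLi, THF, −78 °C; B(OiPr)3, −78 °C → rt; 1 M HCl
Reagents that add atoms: triisopropyl borate, CC(C)OB(OC(C)C)OC(C)C; water, O
Why: Bromine–lithium exchange at −78 °C followed by electrophilic borylation of the aryllithium is the standard arylboronic acid synthesis and is faster than any attack on the benzyl or methyl ethers, and brief mild acid hydrolyses the borate.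

Step 3
Reactants: 6 racemic 4-(trimethylsilyl)but-3-yn-2-ol
Product: 7 racemic 3-bromo-1-(trimethylsilyl)but-1-yne
Conditions: CBr4, PPh3, CH2Cl2, 0 °C
Reagents that add atoms: carbon tetrabromide, BrC(Br)(Br)Br
Why: Appel reaction, in which bromide displaces the alkoxyphosphonium group at the propargylic carbon while the bulky silyl group disfavours SN2′ attack at the alkyne terminus; a racemic bromide is all the next step needs.

Step 4
Reactants: 7 racemic 3-bromo-1-(trimethylsilyl)but-1-yne; 5 (4-benzyloxy-3,5-dimethoxyphenyl)boronic acid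
Product: 9 (R)-[3-(4-benzyloxy-3,5-dimethoxyphenyl)but-1-yn-1-yl]trimethylsilane, via arylethylzinc 8 (not isolated)
Conditions: 5, Et2Zn, toluene, 60 °C; then 7, NiCl2·DME (3 mol%), indanyl-pybox (4 mol%), DME, −20 °C
Reagents that add atoms: none
Why: Enantioconvergent nickel-catalysed Negishi coupling, in which boron-to-zinc exchange gives arylzinc 8, the catalyst formed from divalent NiCl2·DME and the chiral pybox turns both enantiomers of 7 into one propargylic radical, and the chiral arylnickel complex captures it on one face, so the ligand sets the (R)-stereocentre as the C–aryl bond forms.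

Step 5
Reactants: 9 (R)-[3-(4-benzyloxy-3,5-dimethoxyphenyl)but-1-yn-1-yl]trimethylsilane
Product: 10 (S)-2-(benzyloxy)-5-(but-3-yn-2-yl)-1,3-dimethoxybenzene
Conditions: K2CO3 (0.2 equiv), MeOH, 0 °C
Reagents that add atoms: none
Why: Base-catalysed methanolysis of the C(sp)–Si bond (protodesilylation) is fast at 0 °C under conditions too mild to remove the propargylic–benzylic hydrogen, so the centre should be retained (the descriptor becomes S only because the alkynyl branch loses its silicon and drops in priority).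

Step 6
Reactants: 10 (S)-2-(benzyloxy)-5-(but-3-yn-2-yl)-1,3-dimethoxybenzene
Product: 13 (R)-{[3-(4-benzyloxy-3,5-dimethoxyphenyl)but-1-yn-1-yl]oxy}triisopropylsilane, via lithium acetylide 11 (not isolated), via lithium ynolate 12 (not isolated)
Conditions: LiHMDS (2.2 equiv), THF, −78 °C; t-BuOOH (1.1 equiv), −78 → 0 °C; TIPSOTf, −78 °C → rt
Reagents that add atoms: tert-butyl hydroperoxide, CC(C)(C)OO; triisopropylsilyl trifluoromethanesulfonate, CC(C)[Si](OS(=O)(=O)C(F)(F)F)(C(C)C)C(C)C
Why: Electrophilic oxygenation of the lithium acetylide by lithium tert-butyl peroxide gives the lithium ynolate (the known acetylide-to-ynolate oxidation), and the bulky silyl triflate then silylates oxygen and not carbon, while LiHMDS at −78 °C removes only the sp C–H.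

Step 7
Reactants: 13 (R)-{[3-(4-benzyloxy-3,5-dimethoxyphenyl)but-1-yn-1-yl]oxy}triisopropylsilane; 14 3-ethoxycyclobut-2-en-1-one
Product: 19 2-[(1R)-1-(4-benzyloxy-3,5-dimethoxyphenyl)ethyl]-5-ethoxy-3-[(triisopropylsilyl)oxy]phenol, via vinylketene 15 (not isolated), via vinylcyclobutenone 16 (not isolated), via dienylketene 17 (not isolated), via cyclohexadienone 18 (not isolated)
Conditions: toluene (degassed), 80 °C then 110 °C, sealed tube
Reagents that add atoms: none
Why: Heating opens 14 by 4π-electrocyclic ring opening to the ethoxy-substituted vinylketene 15, whose ketene C=C adds [2+2] to the siloxyalkyne to give 16; a second 4π opening gives dienylketene 17, a thermal disrotatory 6π-electrocyclisation gives cyclohexadienone 18, and tautomerisation gives phenol 19. The closest known reaction type is the Danheiser benzannulation of cyclobutenones with trialkylsiloxyalkynes to resorcinol monosilyl ethers, the cyclobutenone here carrying an additional 3-alkoxy group. Ring A is closed by the 6π-electrocyclisation, which re-forms C4a–C8a after the [2+2] step has made C8–C8a and C6–C7. No stereocentre is created, since the ring carbon of 16 is transient, and the existing (R)-centre is not involved in the neutral, aprotic cascade and ends up on C8. The selectivity needed is the regiochemistry of the [2+2] step, secured by the polarisation of the ynol ether: its carbon remote from oxygen is the nucleophilic terminus and bonds to the ketene carbonyl carbon, so the free OH (future O1) and the silyl ether (O7) flank the side chain, the ethoxy group becomes O5, and the only unsubstituted carbon ortho to the OH is the future C4a.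

Step 8
Reactants: 19 2-[(1R)-1-(4-benzyloxy-3,5-dimethoxyphenyl)ethyl]-5-ethoxy-3-[(triisopropylsilyl)oxy]phenol; 20 benzyloxyacetaldehyde
Product: 22 2-(benzyloxy)-1-{3-[(1R)-1-(4-benzyloxy-3,5-dimethoxyphenyl)ethyl]-6-ethoxy-2-hydroxy-4-[(triisopropylsilyl)oxy]phenyl}ethan-1-ol (both carbinol epimers), via bromomagnesium phenolate 21 (not isolated)
Conditions: EtMgBr (1.0 equiv), Et2O, 0 °C; solvent exchange to CH2Cl2; 20, rt; pH 7 buffer
Reagents that add atoms: none
Why: Chelation-controlled ortho-hydroxyalkylation of a bromomagnesium phenolate, in which the aldehyde binds to the phenolate magnesium in the non-coordinating solvent and is delivered through a six-membered transition state to the only free ortho carbon (C4a), forming C4–C4a without acid; the new carbinol centre forms unselectively and is removed in step 9.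

Step 9
Reactants: 22 the diol from step 8
Product: 23 2-(benzyloxy)-1-{3-[(1R)-1-(4-benzyloxy-3,5-dimethoxyphenyl)ethyl]-6-ethoxy-2-hydroxy-4-[(triisopropylsilyl)oxy]phenyl}ethan-1-one
Conditions: MnO2 (activated, excess), CH2Cl2, rt
Reagents that add atoms: none
Why: MnO2 oxidation of a benzylic alcohol, which converts the electron-rich benzylic carbinol selectively into the hydrogen-bonded ortho-hydroxyaryl ketone and leaves the phenol, the ethers and the diarylmethine C–H alone.

Step 10
Reactants: 24 4-(benzyloxy)-3-methoxybenzoic acid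
Product: 25 4-(benzyloxy)-3-methoxybenzoyl chloride
Conditions: (COCl)2, DMF (cat.), CH2Cl2, 0 °C → rt
Reagents that add atoms: oxalyl chloride, O=C(Cl)C(=O)Cl
Why: Acid chloride formation with oxalyl chloride under Vilsmeier-type DMF catalysis, compatible with the aryl benzyl and methyl ethers.

Step 11
Reactants: 23 the ω-benzyloxy ketone from step 9; 25 4-(benzyloxy)-3-methoxybenzoyl chloride
Product: 26 2-(benzyloxy)-1-{3-[(1R)-1-(4-benzyloxy-3,5-dimethoxyphenyl)ethyl]-6-ethoxy-2-hydroxy-4-[(triisopropylsilyl)oxy]phenyl}-3-[4-(benzyloxy)-3-methoxyphenyl]propane-1,3-dione (C2 epimers and enol forms)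
Conditions: LiHMDS (3.3 equiv), THF, −78 °C; 25, −78 → −10 °C; aq. NH4Cl
Reagents that add atoms: none
Why: Lithium-polyanion variant of the Baker–Venkataraman diketone synthesis, in which the phenoxide–enolate dianion of 23 is acylated at its chelated α-alkoxy enolate carbon (C3) by 25 to form C2–C3, the third equivalent of base holding the product as its enolate; the base is too weak to remove the diarylmethine hydrogen, and the new C3 centre is lost on cyclisation.

Step 12
Reactants: 26 the 1,3-diketone from step 11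
Product: 27 3-(benzyloxy)-2-[4-(benzyloxy)-3-methoxyphenyl]-8-[(1R)-1-(4-benzyloxy-3,5-dimethoxyphenyl)ethyl]-5-ethoxy-7-[(triisopropylsilyl)oxy]-4H-chromen-4-one
Conditions: p-TsOH·H2O (cat.), toluene, 80 °C
Reagents that add atoms: none
Why: Acid-catalysed cyclodehydration (6-exo-trig addition of the phenolic O1 to the aroyl carbonyl, then loss of water) closes ring C as the aromatic 4-pyranone, and the carbonyl now on ring A protects the C8 side chain against ipso-protonation and loss.

Step 13
Reactants: 27 the silylated 3-benzyloxyflavone from step 12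
Product: 28 3-(benzyloxy)-2-[4-(benzyloxy)-3-methoxyphenyl]-8-[(1R)-1-(4-benzyloxy-3,5-dimethoxyphenyl)ethyl]-5-ethoxy-7-hydroxy-4H-chromen-4-one
Conditions: TBAF, AcOH, THF, 0 °C
Reagents that add atoms: none
Why: Fluoride-mediated cleavage of the aryl silyl ether, made easy because the chromone 7-oxide is a good leaving group, with acetic acid as buffer so that the product is not held as a phenoxide.

Step 14
Reactants: 28 the 7-hydroxy-3-benzyloxyflavone from step 13
Product: 29 3,5,7-trihydroxy-2-(4-hydroxy-3-methoxyphenyl)-8-[(1R)-1-(4-hydroxy-3,5-dimethoxyphenyl)ethyl]-4H-chromen-4-one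
Conditions: BCl3, C6HMe5, CH2Cl2, −78 → 0 °C; MeOH
Reagents that add atoms: none
Why: Lewis-acid ether cleavage with BCl3, in which the three benzyl ethers are cleaved at −78 °C with pentamethylbenzene trapping the benzyl cation and, on warming, the peri 5-O-ethyl group is removed through the six-membered boron chelate with the C4 carbonyl, whereas the three aryl methyl ethers lack such a chelating carbonyl and should survive at or below 0 °C.

**Compound list**

1 | 4-bromo-2,6-dimethoxyphenol | COc1cc(Br)cc(OC)c1O | starting material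
2 | 2-(benzyloxy)-5-bromo-1,3-dimethoxybenzene | COc1cc(Br)cc(OC)c1OCc1ccccc1 | intermediate
3 | (4-benzyloxy-3,5-dimethoxyphenyl)lithium | [Li]c1cc(OC)c(OCc2ccccc2)c(OC)c1 | intermediate
4 | lithium (4-benzyloxy-3,5-dimethoxyphenyl)triisopropoxyborate | [Li+].CC(C)O[B-](OC(C)C)(OC(C)C)c1cc(OC)c(OCc2ccccc2)c(OC)c1 | intermediate
5 | (4-benzyloxy-3,5-dimethoxyphenyl)boronic acid | OB(O)c1cc(OC)c(OCc2ccccc2)c(OC)c1 | intermediate
6 | racemic 4-(trimethylsilyl)but-3-yn-2-ol | CC(O)C#C[Si](C)(C)C | starting material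
7 | racemic 3-bromo-1-(trimethylsilyl)but-1-yne | CC(Br)C#C[Si](C)(C)C | intermediate
8 | (4-benzyloxy-3,5-dimethoxyphenyl)(ethyl)zinc | CC[Zn]c1cc(OC)c(OCc2ccccc2)c(OC)c1 | intermediate
9 | (R)-[3-(4-benzyloxy-3,5-dimethoxyphenyl)but-1-yn-1-yl]trimethylsilane | C[Si](C)(C)C#C[C@H](C)c1cc(OC)c(OCc2ccccc2)c(OC)c1 | intermediate
10 | (S)-2-(benzyloxy)-5-(but-3-yn-2-yl)-1,3-dimethoxybenzene | C#C[C@H](C)c1cc(OC)c(OCc2ccccc2)c(OC)c1 | intermediate
11 | lithium (3R)-3-(4-benzyloxy-3,5-dimethoxyphenyl)but-1-yn-1-ide | [Li]C#C[C@H](C)c1cc(OC)c(OCc2ccccc2)c(OC)c1 | intermediate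
12 | lithium (3R)-3-(4-benzyloxy-3,5-dimethoxyphenyl)but-1-yn-1-olate | [Li]OC#C[C@H](C)c1cc(OC)c(OCc2ccccc2)c(OC)c1 | intermediate
13 | (R)-{[3-(4-benzyloxy-3,5-dimethoxyphenyl)but-1-yn-1-yl]oxy}triisopropylsilane | CC(C)[Si](OC#C[C@H](C)c1cc(OC)c(OCc2ccccc2)c(OC)c1)(C(C)C)C(C)C | intermediate
14 | 3-ethoxycyclobut-2-en-1-one | CCOC1=CC(=O)C1 | starting material
15 | 3-ethoxybuta-1,3-dien-1-one (vinylketene) | CCOC(=C)C=C=O | intermediate
16 | 2-[(1R)-1-(4-benzyloxy-3,5-dimethoxyphenyl)ethyl]-4-(1-ethoxyethenyl)-3-[(triisopropylsilyl)oxy]cyclobut-2-en-1-one (ring carbon C4 unassigned) | CCOC(=C)C1C(=O)C([C@H](C)c2cc(OC)c(OCc3ccccc3)c(OC)c2)=C1O[Si](C(C)C)(C(C)C)C(C)C | intermediate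
17 | (3E)-2-[(1R)-1-(4-benzyloxy-3,5-dimethoxyphenyl)ethyl]-5-ethoxy-3-[(triisopropylsilyl)oxy]hexa-1,3,5-trien-1-one (dienylketene) | CCOC(=C)/C=C(/O[Si](C(C)C)(C(C)C)C(C)C)C(=C=O)[C@H](C)c1cc(OC)c(OCc2ccccc2)c(OC)c1 | intermediate
18 | 2-[(1R)-1-(4-benzyloxy-3,5-dimethoxyphenyl)ethyl]-5-ethoxy-3-[(triisopropylsilyl)oxy]cyclohexa-2,4-dien-1-one | CCOC1=CC(O[Si](C(C)C)(C(C)C)C(C)C)=C([C@H](C)c2cc(OC)c(OCc3ccccc3)c(OC)c2)C(=O)C1 | intermediate
19 | 2-[(1R)-1-(4-benzyloxy-3,5-dimethoxyphenyl)ethyl]-5-ethoxy-3-[(triisopropylsilyl)oxy]phenol | CCOc1cc(O)c([C@H](C)c2cc(OC)c(OCc3ccccc3)c(OC)c2)c(O[Si](C(C)C)(C(C)C)C(C)C)c1 | intermediate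
20 | benzyloxyacetaldehyde | O=CCOCc1ccccc1 | starting material
21 | bromomagnesium phenolate of 19 | CCOc1cc(O[Mg]Br)c([C@H](C)c2cc(OC)c(OCc3ccccc3)c(OC)c2)c(O[Si](C(C)C)(C(C)C)C(C)C)c1 | intermediate
22 | 2-(benzyloxy)-1-{3-[(1R)-1-(4-benzyloxy-3,5-dimethoxyphenyl)ethyl]-6-ethoxy-2-hydroxy-4-[(triisopropylsilyl)oxy]phenyl}ethan-1-ol (carbinol epimers) | CCOc1cc(O[Si](C(C)C)(C(C)C)C(C)C)c([C@H](C)c2cc(OC)c(OCc3ccccc3)c(OC)c2)c(O)c1C(O)COCc1ccccc1 | intermediate
23 | 2-(benzyloxy)-1-{3-[(1R)-1-(4-benzyloxy-3,5-dimethoxyphenyl)ethyl]-6-ethoxy-2-hydroxy-4-[(triisopropylsilyl)oxy]phenyl}ethan-1-one | CCOc1cc(O[Si](C(C)C)(C(C)C)C(C)C)c([C@H](C)c2cc(OC)c(OCc3ccccc3)c(OC)c2)c(O)c1C(=O)COCc1ccccc1 | intermediate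
24 | 4-(benzyloxy)-3-methoxybenzoic acid | O=C(O)c1ccc(OCc2ccccc2)c(OC)c1 | starting material
25 | 4-(benzyloxy)-3-methoxybenzoyl chloride | O=C(Cl)c1ccc(OCc2ccccc2)c(OC)c1 | intermediate
26 | 2-(benzyloxy)-1-{3-[(1R)-1-(4-benzyloxy-3,5-dimethoxyphenyl)ethyl]-6-ethoxy-2-hydroxy-4-[(triisopropylsilyl)oxy]phenyl}-3-[4-(benzyloxy)-3-methoxyphenyl]propane-1,3-dione (C2 epimers) | CCOc1cc(O[Si](C(C)C)(C(C)C)C(C)C)c([C@H](C)c2cc(OC)c(OCc3ccccc3)c(OC)c2)c(O)c1C(=O)C(OCc1ccccc1)C(=O)c1ccc(OCc2ccccc2)c(OC)c1 | intermediate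
27 | 3-(benzyloxy)-2-[4-(benzyloxy)-3-methoxyphenyl]-8-[(1R)-1-(4-benzyloxy-3,5-dimethoxyphenyl)ethyl]-5-ethoxy-7-[(triisopropylsilyl)oxy]-4H-chromen-4-one | COc1cc(-c2oc3c([C@H](C)c4cc(OC)c(OCc5ccccc5)c(OC)c4)c(O[Si](C(C)C)(C(C)C)C(C)C)cc(OCC)c3c(=O)c2OCc2ccccc2)ccc1OCc1ccccc1 | intermediate
28 | 3-(benzyloxy)-2-[4-(benzyloxy)-3-methoxyphenyl]-8-[(1R)-1-(4-benzyloxy-3,5-dimethoxyphenyl)ethyl]-5-ethoxy-7-hydroxy-4H-chromen-4-one | COc1cc(-c2oc3c([C@H](C)c4cc(OC)c(OCc5ccccc5)c(OC)c4)c(O)cc(OCC)c3c(=O)c2OCc2ccccc2)ccc1OCc1ccccc1 | intermediate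
29 | 3,5,7-trihydroxy-2-(4-hydroxy-3-methoxyphenyl)-8-[(1R)-1-(4-hydroxy-3,5-dimethoxyphenyl)ethyl]-4H-chromen-4-one | COc1cc(-c2oc3c([C@H](C)c4cc(OC)c(O)c(OC)c4)c(O)cc(O)c3c(=O)c2O)ccc1O | target

**Step count and risks**

Total steps: 14. Longest linear sequence: 12 steps (steps 1, 2, 4, 5, 6, 7, 8, 9, 11, 12, 13, 14, from 4-bromo-2,6-dimethoxyphenol).

Steps most likely to fail:

1. Step 7. The alkoxy-substituted vinylketene may be lost to self-condensation or to acylation of the phenolic product before it meets the alkyne. The vinylogous-ester cyclobutenone may also need temperatures at which the siloxyalkyne rearranges to a silylketene. The fallback sets out from 13 and generates the same vinylketene 15 cold, without the cyclobutenone. Commercial ethyl (E)-3-ethoxybut-2-enoate is saponified (LiOH, THF/H2O) to (E)-3-ethoxybut-2-enoic acid F1. This is converted with (COCl)2 and catalytic DMF into (E)-3-ethoxybut-2-enoyl chloride F2. Slow addition of F2 to 13 and Et3N in CH2Cl2 at 0 °C gives 15 by 1,4-dehydrochlorination, and 15 is trapped by the ynol ether as vinylcyclobutenone 16. Brief warming in toluene then takes 16 through 17 and 18, and the route is rejoined at 19.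

2. Step 8. The hindered magnesium phenolate may react sluggishly. Alternatively the electron-rich benzylic alkoxide may ionise to a quinone methide that is captured by a second phenolate, giving diarylmethane. The fallback sets out from 19 and reverses the polarity of the C4–C4a bond formation. Ortho-formylation (MgCl2, Et3N, (CH2O)n, MeCN, reflux) gives 3-[(1R)-1-(4-benzyloxy-3,5-dimethoxyphenyl)ethyl]-6-ethoxy-2-hydroxy-4-[(triisopropylsilyl)oxy]benzaldehyde F3. After deprotonation of the phenol with LiHMDS, (benzyloxymethyl)lithium is added at −78 °C; it is made from tributyl[(benzyloxy)methyl]stannane and n-BuLi. This rejoins the route at 22.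

3. Step 14. The peri ethyl ether may cleave incompletely at temperatures where the methyl ethers are still safe, or a methyl ether next to a boron-bound phenoxide may be lost on warming. The fallback sets out from 28 and separates the two tasks. Neutral hydrogenolysis (H2, Pd/C, EtOAc/MeOH) removes the three benzyl groups to give 5-ethoxy-3,7-dihydroxy-2-(4-hydroxy-3-methoxyphenyl)-8-[(1R)-1-(4-hydroxy-3,5-dimethoxyphenyl)ethyl]-4H-chromen-4-one F4. Chelation-controlled dealkylation with AlCl3 in MeCN then removes only the ether peri to the C4 carbonyl and rejoins the route at 29.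

Further compounds
F1 | step 7 | (E)-3-ethoxybut-2-enoic acid | CCO/C(C)=C/C(=O)O
F2 | step 7 | (E)-3-ethoxybut-2-enoyl chloride | CCO/C(C)=C/C(=O)Cl
F3 | step 8 | 3-[(1R)-1-(4-benzyloxy-3,5-dimethoxyphenyl)ethyl]-6-ethoxy-2-hydroxy-4-[(triisopropylsilyl)oxy]benzaldehyde | CCOc1cc(O[Si](C(C)C)(C(C)C)C(C)C)c([C@H](C)c2cc(OC)c(OCc3ccccc3)c(OC)c2)c(O)c1C=O
F4 | step 14 | 5-ethoxy-3,7-dihydroxy-2-(4-hydroxy-3-methoxyphenyl)-8-[(1R)-1-(4-hydroxy-3,5-dimethoxyphenyl)ethyl]-4H-chromen-4-one | COc1cc(-c2oc3c([C@H](C)c4cc(OC)c(O)c(OC)c4)c(O)cc(OCC)c3c(=O)c2O)ccc1O
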